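**Retrosynthetic overview**
- The target comes from a macrocyclic triene by epoxidation of C1=C10 last, after the C8 angelate is installed with inversion on a macrocyclic C8 alcohol.
- Key disconnection C7–C8: a butenolide-derived allylchromium, nucleophilic at C7 (the β-carbon of the unsaturated lactone, a homoenolate equivalent), attacks the C8 aldehyde. This one step closes the ten-membered ring and creates the α-methylene lactone, C7 and C8.
- Ring order: butenolide (ring-closing metathesis of a 2-(bromomethyl)acrylate), then the ten-membered carbocycle (C7–C8), then the epoxide.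
- Open chain: C5–C6 by asymmetric Ni/Cr coupling of a Z-vinyl iodide with acrolein; Z-C4=C5 and C15 by anti-carbomagnesiation of a propargylic alcohol; C3 by asymmetric alkynylation; E-C1=C10 by carboalumination of a silylated butynol trapped with oxirane.

Assumption: positions are given in germacrane numbering (ring C1–C10, lactone arm C11–C13, C14 on C10, C15 on C4), and the silyl ether of but-3-yn-1-ol is bought as such.

**Route**

Step 1
Reactants: 1 tert-butyl(but-3-yn-1-yloxy)dimethylsilane; 2 oxirane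
Product: 5 (3E)-6-[(tert-butyldimethylsilyl)oxy]-4-methylhex-3-en-1-ol, via alkenyldimethylalane 3 (not isolated), via lithium alkenylalanate 4 (not isolated)
Conditions: AlMe3 (2.5 equiv), Cp2ZrCl2 (0.25 equiv), CH2Cl2, 0 °C → rt; volatiles removed; n-BuLi (1 equiv), hexane, −78 → 0 °C; 2 (3 equiv), THF, −78 °C → rt
Reagents that add atoms: trimethylaluminium, C[Al](C)C
Why: Negishi zirconium-catalysed carboalumination adds Me and Al syn across the terminal alkyne with Me on the internal carbon, and the alanate made with n-BuLi opens oxirane with retention at the alkenyl carbon, so the E-trisubstituted C1=C10 alkene and the C2–C3 unit are installed together.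

Step 2
Reactants: 5 (3E)-6-[(tert-butyldimethylsilyl)oxy]-4-methylhex-3-en-1-ol
Product: 6 (3E)-6-[(tert-butyldimethylsilyl)oxy]-4-methylhex-3-enal
Conditions: Dess–Martin periodinane (1.2 equiv), NaHCO3, CH2Cl2, 0 °C → rt; used crude
Reagents that add atoms: none
Why: Dess–Martin oxidation is neutral and fast, so the primary alcohol becomes the β,γ-unsaturated aldehyde without the alkene moving into conjugation and without loss of the silyl ether.

Step 3
Reactants: 6 (3E)-6-[(tert-butyldimethylsilyl)oxy]-4-methylhex-3-enal; 7 ethynyltrimethylsilane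
Product: 9 (3S,5E)-8-[(tert-butyldimethylsilyl)oxy]-6-methyloct-5-en-1-yn-3-ol, via C-silylated alkynol 8 (not isolated)
Conditions: 7 (3 equiv), Me2Zn (3 equiv), ProPhenol (20 mol %, whichever enantiomer gives the S alcohol), Ph3PO (40 mol %), toluene, 0 °C; then K2CO3, MeOH, rt
Reagents that add atoms: none
Why: Zinc–ProPhenol asymmetric alkynylation delivers the alkynyl group to the Re face of the aldehyde under amine-free conditions and sets C3 as S (sense to be confirmed by Mosher ester), after which K2CO3 in MeOH cleaves only the C–Si bond.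

Step 4
Reactants: 9 (3S,5E)-8-[(tert-butyldimethylsilyl)oxy]-6-methyloct-5-en-1-yn-3-ol
Product: 11 (1Z,3S,5E)-8-[(tert-butyldimethylsilyl)oxy]-1-iodo-2,6-dimethylocta-1,5-dien-3-ol, via cyclic alkenylmagnesium alkoxide 10 (not isolated)
Conditions: MeMgBr (3.5 equiv), CuI (20 mol %), THF, −20 °C → rt, 16 h; then I2 (1.5 equiv), −78 → 0 °C
Reagents that add atoms: methylmagnesium bromide, C[Mg]Br; iodine, II
Why: Copper-catalysed anti-carbomagnesiation of the propargylic alkoxide puts methyl on the carbon next to the carbinol and magnesium on the terminal carbon inside a five-membered chelate, and iodinolysis with retention gives the vinyl iodide with iodine cis to C3, which is the Z geometry of C4=C5; C3 is untouched.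

Step 5
Reactants: 11 (1Z,3S,5E)-8-[(tert-butyldimethylsilyl)oxy]-1-iodo-2,6-dimethylocta-1,5-dien-3-ol; 12 methacrylic anhydride
Product: 13 (1Z,3S,5E)-8-[(tert-butyldimethylsilyl)oxy]-1-iodo-2,6-dimethylocta-1,5-dien-3-yl 2-methylprop-2-enoate
Conditions: 12 (1.5 equiv), Et3N, DMAP (10 mol %), CH2Cl2, 0 °C
Reagents that add atoms: none
Why: DMAP-catalysed acylation of the secondary allylic alcohol installs the C3 methacrylate early, so O3 never needs a protecting group, and no stereocentre is affected.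

Step 6
Reactants: 13 (1Z,3S,5E)-8-[(tert-butyldimethylsilyl)oxy]-1-iodo-2,6-dimethylocta-1,5-dien-3-yl 2-methylprop-2-enoate; 14 acrolein (prop-2-enal)
Product: 16 (3S,4Z,6S,8E)-11-[(tert-butyldimethylsilyl)oxy]-3-hydroxy-5,9-dimethylundeca-1,4,8-trien-6-yl 2-methylprop-2-enoate, via alkenylchromium dichloride 15 (not isolated)
Conditions: CrCl2 (4 equiv), N-[2-(4-isopropyl-4,5-dihydrooxazol-2-yl)-6-methylphenyl]methanesulfonamide (4.4 equiv, using the enantiomer that gives the drawn carbinol), Et3N (4.4 equiv), THF, rt; then NiCl2 (5 mol %), 13, 14 (3 equiv), rt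
Reagents that add atoms: none
Why: Nozaki–Hiyama–Kishi coupling, in which zerovalent nickel inserts into the C–I bond with retention of the Z geometry, the alkenylchromium 15 (trivalent chromium) adds 1,2 to acrolein without touching the esters, and the chiral sulfonamide on chromium directs attack to the Re face of the aldehyde to set the carbinol (S here, R at C6 once the lactone is formed; sense to be confirmed by Mosher ester).

Step 7
Reactants: 16 (3S,4Z,6S,8E)-11-[(tert-butyldimethylsilyl)oxy]-3-hydroxy-5,9-dimethylundeca-1,4,8-trien-6-yl 2-methylprop-2-enoate; 17 2-(bromomethyl)prop-2-enoic acid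
Product: 18 (3S,4Z,6S,8E)-11-[(tert-butyldimethylsilyl)oxy]-5,9-dimethyl-6-[(2-methylprop-2-enoyl)oxy]undeca-1,4,8-trien-3-yl 2-(bromomethyl)prop-2-enoate
Conditions: 17 (1.5 equiv), DCC (1.5 equiv), DMAP (5 mol %), CH2Cl2, −20 → 0 °C
Reagents that add atoms: none
Why: Steglich esterification with little DMAP at low temperature acylates the bis-allylic alcohol faster than DMAP attacks the allylic bromide, and the carbinol configuration is retained because its C–O bond is not broken.

Step 8
Reactants: 18 (3S,4Z,6S,8E)-11-[(tert-butyldimethylsilyl)oxy]-5,9-dimethyl-6-[(2-methylprop-2-enoyl)oxy]undeca-1,4,8-trien-3-yl 2-(bromomethyl)prop-2-enoate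
Product: 19 (1Z,3S,5E)-1-[(2R)-4-(bromomethyl)-5-oxo-2,5-dihydrofuran-2-yl]-8-[(tert-butyldimethylsilyl)oxy]-2,6-dimethylocta-1,5-dien-3-yl 2-methylprop-2-enoate
Conditions: second-generation Hoveyda–Grubbs catalyst, RuCl2(H2IMes)(=CH-C6H4-2-OiPr) (10 mol %), toluene (5 mM), 70 °C
Reagents that add atoms: none
Why: Ring-closing metathesis, in which the ruthenium alkylidene formed at the monosubstituted vinyl group closes the five-membered ring onto the 2-substituted acrylate with loss of ethene, faster than seven- or eight-membered closure onto the trisubstituted alkene or the methacrylate, giving the 3-(bromomethyl)butenolide with C6 unchanged.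

Step 9
Reactants: 19 (1Z,3S,5E)-1-[(2R)-4-(bromomethyl)-5-oxo-2,5-dihydrofuran-2-yl]-8-[(tert-butyldimethylsilyl)oxy]-2,6-dimethylocta-1,5-dien-3-yl 2-methylprop-2-enoate
Product: 20 (1Z,3S,5E)-1-[(2R)-4-(bromomethyl)-5-oxo-2,5-dihydrofuran-2-yl]-8-hydroxy-2,6-dimethylocta-1,5-dien-3-yl 2-methylprop-2-enoate
Conditions: HF·pyridine, pyridine, THF, 0 °C → rt
Reagents that add atoms: none
Why: Pyridine-buffered HF·pyridine cleaves the primary silyl ether while the allylic bromide, the two esters and the butenolide survive.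

Step 10
Reactants: 20 (1Z,3S,5E)-1-[(2R)-4-(bromomethyl)-5-oxo-2,5-dihydrofuran-2-yl]-8-hydroxy-2,6-dimethylocta-1,5-dien-3-yl 2-methylprop-2-enoate
Product: 21 (1Z,3S,5E)-1-[(2R)-4-(bromomethyl)-5-oxo-2,5-dihydrofuran-2-yl]-2,6-dimethyl-8-oxoocta-1,5-dien-3-yl 2-methylprop-2-enoate
Conditions: Dess–Martin periodinane (1.3 equiv), NaHCO3, CH2Cl2, 0 °C; used at once
Reagents that add atoms: none
Why: Buffered Dess–Martin oxidation gives the β,γ-unsaturated aldehyde under neutral conditions that neither isomerise the alkene nor epimerise the γ-position of the butenolide.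

Step 11
Reactants: 21 (1Z,3S,5E)-1-[(2R)-4-(bromomethyl)-5-oxo-2,5-dihydrofuran-2-yl]-2,6-dimethyl-8-oxoocta-1,5-dien-3-yl 2-methylprop-2-enoate
Product: 23 (3S,6R,7R,8S)-8-hydroxy-3-[(2-methylprop-2-enoyl)oxy]germacra-1(10)E,4Z,11(13)-trien-12,6-olide, via allylchromium dichloride 22 (not isolated)
Conditions: CrCl2 (10 equiv), THF, rt, syringe-pump addition of 21 over 10 h (final 2 mM)
Reagents that add atoms: none
Why: Proposed new method: CrCl2 reduces the allylic C–Br bond to the allylchromium 22 (trivalent chromium), in which C7, the normally electrophilic β-carbon of the unsaturated lactone, is the nucleophilic γ-terminus (a homoenolate equivalent) and attacks the C8 aldehyde through a chair Zimmerman–Traxler transition state; the endocyclic C7=C11 bond fixes the reagent as an E-type allylmetal, so C9 sits equatorial and the 7,8-anti adduct (8S) results, and because C9 is tied to C5 the aldehyde can reach only the butenolide face opposite C5 (the cis approach forces a C5/C9 clash), giving the trans-fused lactone (7R) with the alkene transposed to C11=C13; the closest known reactions are the intermolecular chromium-mediated γ-allylation of aldehydes with 3-(bromomethyl)furan-2(5H)-one and the Nozaki–Hiyama macrocyclisation of ω-formyl allylic halides to ten-membered germacrane rings.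

Step 12
Reactants: 23 (3S,6R,7R,8S)-8-hydroxy-3-[(2-methylprop-2-enoyl)oxy]germacra-1(10)E,4Z,11(13)-trien-12,6-olide; 24 angelic acid, (2Z)-2-methylbut-2-enoic acid
Product: 25 (3S,6R,7R,8R)-8-[(2Z)-2-methylbut-2-enoyloxy]-3-[(2-methylprop-2-enoyl)oxy]germacra-1(10)E,4Z,11(13)-trien-12,6-olide
Conditions: PPh3 (3 equiv), DIAD (3 equiv), 24 (3 equiv), toluene, 0 °C → rt (betaine pre-formed)
Reagents that add atoms: none
Why: Mitsunobu reaction, in which angelate displaces the C8 oxyphosphonium group by SN2 and inverts 8S to the required 8R, while the Z geometry of the angelate is kept because the acid reacts as a carboxylate nucleophile and its carbonyl is never activated.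

Step 13
Reactants: 25 (3S,6R,7R,8R)-8-[(2Z)-2-methylbut-2-enoyloxy]-3-[(2-methylprop-2-enoyl)oxy]germacra-1(10)E,4Z,11(13)-trien-12,6-olide
Product: 26 (1R,3S,6R,7R,8R,10R)-1,10-epoxy-8-[(2Z)-2-methylbut-2-enoyloxy]-3-[(2-methylprop-2-enoyl)oxy]germacra-4Z,11(13)-dien-12,6-olide (CNP0294228.1)
Conditions: mCPBA (1.1 equiv), NaHCO3, CH2Cl2, 0 °C
Reagents that add atoms: mCPBA (3-chloroperoxybenzoic acid), O=C(OO)c1cccc(Cl)c1
Why: Prilezhaev epoxidation, in which the peracid reacts only with the electron-rich, unconjugated C1=C10 alkene (C4=C5 is deactivated by two allylic acyloxy groups and the other alkenes are conjugated to carbonyls) from its exposed outer face, and the E geometry is carried into the trans epoxide with 1R,10R as in the natural 1β,10α-epoxy heliangolides.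

**Compound list**

1 | tert-butyl(but-3-yn-1-yloxy)dimethylsilane | C#CCCO[Si](C)(C)C(C)(C)C | starting material
2 | oxirane (ethylene oxide) | C1CO1 | starting material
3 | [(1E)-4-[(tert-butyldimethylsilyl)oxy]-2-methylbut-1-en-1-yl]dimethylalane | C[Al](C)/C=C(\C)CCO[Si](C)(C)C(C)(C)C | intermediate
4 | lithium butyl[(1E)-4-[(tert-butyldimethylsilyl)oxy]-2-methylbut-1-en-1-yl]dimethylalanate | [Li+].CCCC[Al-](C)(C)/C=C(\C)CCO[Si](C)(C)C(C)(C)C | intermediate
5 | (3E)-6-[(tert-butyldimethylsilyl)oxy]-4-methylhex-3-en-1-ol | OCC/C=C(\C)CCO[Si](C)(C)C(C)(C)C | intermediate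
6 | (3E)-6-[(tert-butyldimethylsilyl)oxy]-4-methylhex-3-enal | O=CC/C=C(\C)CCO[Si](C)(C)C(C)(C)C | intermediate
7 | ethynyltrimethylsilane | C#C[Si](C)(C)C | starting material
8 | (3S,5E)-8-[(tert-butyldimethylsilyl)oxy]-6-methyl-1-(trimethylsilyl)oct-5-en-1-yn-3-ol | O[C@@H](C/C=C(\C)CCO[Si](C)(C)C(C)(C)C)C#C[Si](C)(C)C | intermediate
9 | (3S,5E)-8-[(tert-butyldimethylsilyl)oxy]-6-methyloct-5-en-1-yn-3-ol | O[C@@H](C/C=C(\C)CCO[Si](C)(C)C(C)(C)C)C#C | intermediate
10 | (5S)-5-[(2E)-5-[(tert-butyldimethylsilyl)oxy]-3-methylpent-2-en-1-yl]-4-methyl-2,5-dihydro-1,2-oxamagnesole (cyclic alkenylmagnesium alkoxide) | CC1=C[Mg]O[C@H]1C/C=C(\C)CCO[Si](C)(C)C(C)(C)C | intermediate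
11 | (1Z,3S,5E)-8-[(tert-butyldimethylsilyl)oxy]-1-iodo-2,6-dimethylocta-1,5-dien-3-ol | O[C@@H](C/C=C(\C)CCO[Si](C)(C)C(C)(C)C)/C(C)=C\I | intermediate
12 | methacrylic anhydride | CC(=C)C(=O)OC(=O)C(C)=C | starting material
13 | (1Z,3S,5E)-8-[(tert-butyldimethylsilyl)oxy]-1-iodo-2,6-dimethylocta-1,5-dien-3-yl 2-methylprop-2-enoate | C=C(C)C(=O)O[C@@H](C/C=C(\C)CCO[Si](C)(C)C(C)(C)C)/C(C)=C\I | intermediate
14 | acrolein (prop-2-enal) | C=CC=O | starting material
15 | dichloro[(1Z,3S,5E)-8-[(tert-butyldimethylsilyl)oxy]-2,6-dimethyl-3-[(2-methylprop-2-enoyl)oxy]octa-1,5-dien-1-yl]chromium | C=C(C)C(=O)O[C@@H](C/C=C(\C)CCO[Si](C)(C)C(C)(C)C)/C(C)=C\[Cr](Cl)Cl | intermediate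
16 | (3S,4Z,6S,8E)-11-[(tert-butyldimethylsilyl)oxy]-3-hydroxy-5,9-dimethylundeca-1,4,8-trien-6-yl 2-methylprop-2-enoate | C=C(C)C(=O)O[C@@H](C/C=C(\C)CCO[Si](C)(C)C(C)(C)C)/C(C)=C\[C@H](C=C)O | intermediate
17 | 2-(bromomethyl)prop-2-enoic acid | C=C(CBr)C(=O)O | starting material
18 | (3S,4Z,6S,8E)-11-[(tert-butyldimethylsilyl)oxy]-5,9-dimethyl-6-[(2-methylprop-2-enoyl)oxy]undeca-1,4,8-trien-3-yl 2-(bromomethyl)prop-2-enoate | C=C(C)C(=O)O[C@@H](C/C=C(\C)CCO[Si](C)(C)C(C)(C)C)/C(C)=C\[C@H](C=C)OC(=O)C(=C)CBr | intermediate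
19 | (1Z,3S,5E)-1-[(2R)-4-(bromomethyl)-5-oxo-2,5-dihydrofuran-2-yl]-8-[(tert-butyldimethylsilyl)oxy]-2,6-dimethylocta-1,5-dien-3-yl 2-methylprop-2-enoate | C=C(C)C(=O)O[C@@H](C/C=C(\C)CCO[Si](C)(C)C(C)(C)C)/C(C)=C\[C@H]1OC(=O)C(CBr)=C1 | intermediate
20 | (1Z,3S,5E)-1-[(2R)-4-(bromomethyl)-5-oxo-2,5-dihydrofuran-2-yl]-8-hydroxy-2,6-dimethylocta-1,5-dien-3-yl 2-methylprop-2-enoate | C=C(C)C(=O)O[C@@H](C/C=C(\C)CCO)/C(C)=C\[C@H]1OC(=O)C(CBr)=C1 | intermediate
21 | (1Z,3S,5E)-1-[(2R)-4-(bromomethyl)-5-oxo-2,5-dihydrofuran-2-yl]-2,6-dimethyl-8-oxoocta-1,5-dien-3-yl 2-methylprop-2-enoate | C=C(C)C(=O)O[C@@H](C/C=C(\C)CC=O)/C(C)=C\[C@H]1OC(=O)C(CBr)=C1 | intermediate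
22 | allylchromium dichloride of 21 (CH2–CrCl2 in place of CH2Br on the butenolide) | C=C(C)C(=O)O[C@@H](C/C=C(\C)CC=O)/C(C)=C\[C@H]1OC(=O)C(C[Cr](Cl)Cl)=C1 | intermediate
23 | (3S,6R,7R,8S)-8-hydroxy-3-[(2-methylprop-2-enoyl)oxy]germacra-1(10)E,4Z,11(13)-trien-12,6-olide | C=C(C)C(=O)O[C@H]1C/C=C(\C)C[C@H](O)[C@H]2C(=C)C(=O)O[C@@H]2/C=C\1C | intermediate
24 | angelic acid, (2Z)-2-methylbut-2-enoic acid | C/C=C(/C)C(=O)O | starting material
25 | (3S,6R,7R,8R)-8-[(2Z)-2-methylbut-2-enoyloxy]-3-[(2-methylprop-2-enoyl)oxy]germacra-1(10)E,4Z,11(13)-trien-12,6-olide | C=C(C)C(=O)O[C@H]1C/C=C(\C)C[C@@H](OC(=O)/C(C)=C\C)[C@H]2C(=C)C(=O)O[C@@H]2/C=C\1C | intermediate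
26 | (1R,3S,6R,7R,8R,10R)-1,10-epoxy-8-[(2Z)-2-methylbut-2-enoyloxy]-3-[(2-methylprop-2-enoyl)oxy]germacra-4Z,11(13)-dien-12,6-olide (CNP0294228.1) | C=C(C)C(=O)O[C@H]1C[C@H]2O[C@]2(C)C[C@@H](OC(=O)/C(C)=C\C)[C@H]2C(=C)C(=O)O[C@@H]2/C=C\1C | target

**Totals**
- Total step count: 13.
- Longest linear sequence: 13 steps (1 → 26); the route is fully linear.

**Steps most likely to fail, with fallbacks**

Step 11 (ring closure). The risks are oligomerisation, simple reduction of the bromide, or formation of the cis-fused or 8R diastereomer. The fallback sets out from 21 and comes back at 25. The bromide is exchanged for tin with hexabutylditin and Pd(PPh3)4 in THF to give the allylstannane aldehyde F1, which is isolable. F1 is cyclised by slow addition to BF3·OEt2 in CH2Cl2 at −78 °C. This Lewis-acid SE2′ addition runs through an open antiperiplanar transition state, which favours the 7,8-syn adduct, the (8R)-alcohol F2. F2 is then esterified with retention by the mixed anhydride of 24 (2,4,6-trichlorobenzoyl chloride, Et3N, toluene, 80 °C) to give 25.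

Step 12 (SN2 at a ring carbinol next to C7). The risks are elimination towards C9 or no reaction. The fallback sets out from 23 and comes back at 25 by an oxidation–reduction inversion. Dess–Martin oxidation gives the 8-ketone F3. Luche reduction (NaBH4, CeCl3·7H2O, MeOH/THF, −78 °C) delivers hydride from the face away from the lactone arm on C7 to give the (8R)-alcohol F2, the same compound as in the fallback above. Mixed-anhydride esterification with 24 as above gives 25.

Step 6 (reagent-controlled addition to acrolein). The risks are low selectivity at the new carbinol or nickel-promoted side reactions of the methacrylate. The fallback sets out from 13 and comes back at 16 by making the carbinol through a ketone. Carbonylative Stille coupling of 13 with tributyl(vinyl)tin (CO 1 atm, Pd(PPh3)4, THF, 50 °C) gives the cross-conjugated dienone F4. Reduction with (R)-2-methyl-CBS-oxazaborolidine and catecholborane in toluene at −78 °C, with the branched Z-alkenyl arm acting as the large group, gives the S-carbinol 16.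

**Further compounds**

F1 | step 11 | (1Z,3S,5E)-2,6-dimethyl-8-oxo-1-[(2R)-5-oxo-4-[(tributylstannyl)methyl]-2,5-dihydrofuran-2-yl]octa-1,5-dien-3-yl 2-methylprop-2-enoate | C=C(C)C(=O)O[C@@H](C/C=C(\C)CC=O)/C(C)=C\[C@H]1OC(=O)C(C[Sn](CCCC)(CCCC)CCCC)=C1
F2 | step 11 | (3S,6R,7R,8R)-8-hydroxy-3-[(2-methylprop-2-enoyl)oxy]germacra-1(10)E,4Z,11(13)-trien-12,6-olide | C=C(C)C(=O)O[C@H]1C/C=C(\C)C[C@@H](O)[C@H]2C(=C)C(=O)O[C@@H]2/C=C\1C
F3 | step 12 | (3S,6R,7S)-3-[(2-methylprop-2-enoyl)oxy]-8-oxogermacra-1(10)E,4Z,11(13)-trien-12,6-olide | C=C(C)C(=O)O[C@H]1C/C=C(\C)CC(=O)[C@H]2C(=C)C(=O)O[C@@H]2/C=C\1C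
F4 | step 6 | (4Z,6S,8E)-11-[(tert-butyldimethylsilyl)oxy]-5,9-dimethyl-3-oxoundeca-1,4,8-trien-6-yl 2-methylprop-2-enoate | C=C(C)C(=O)O[C@@H](C/C=C(\C)CCO[Si](C)(C)C(C)(C)C)/C(C)=C\C(=O)C=C
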